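(The readings are simulated for an exercise.)

The slowness of the winter flask after its first readings can be read in two ways: the reagent has gone, or forward and back rates have come level.

| flask | substrate | reagent | remark | time |
|---|---|---|---|---|
| winter | 0.50 mM | 0.75 mM | the very flask that is asked about, followed so far |  |
| noon | 0.25 mM | 0.75 mM | run made earlier |  |
| flask | 0.50 mM | 0.750 mM |  | 4.0 min |

- winter (time / s: substrate / %, tris adduct / %, single product / %): 10.0: 32, 2, 54; 25.0: 23, 9, 56; 40.0: 25, 6, 58; 60.0: 26, 4, 56; 90.0: 22, 7, 56; 120: 24, 3, 57
- noon (time / min: substrate / %, tris adduct / %, single product / %): 0.250: 13, 9, 53; 0.833: 10, 14, 53; 1.33: 8, 10, 54; 2.00: 4, 9, 55; 3.00: 11, 12, 51; 4.00: 10, 9, 54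

(each reading ± 2 percentage points)

- the reaction counts as stopped when no species that holds the substrate changes by six tenths of a point or more over the second half of the time

* why nothing more happens at 4.0 min, or that something still does (all of the substrate has reacted / forward and back rates have come level / it is still moving / the reagent has run out first)
* part of the substrate gone at 4.0 min
* the tris adduct standing at 4.0 min, as a percentage of the substrate charged
* the single product standing at 4.0 min, as a percentage of the substrate charged
* amount of tris adduct if the flask were left three thousand times as long, in percent of the substrate charged

From 25.0 s on, the winter readings average 24.0 % substrate, 5.80 % tris adduct and 56.6 % single product. Working with the fraction left, the dose is the natural logarithm of substrate charged over substrate left, here 1.43, and in a one-way, pseudo-first-order loss it grows in step with c(reagent) and time. The first reading gives a dose rate of 0.114 s⁻¹, and since c(reagent) stood at or below its charge, each unit of c(reagent) buys at least 152 M⁻¹ s⁻¹. Counting 1, 2 and 3 reagent for the single product, the unseen share taken as bis adduct, and the tris adduct, the winter flask has spent 0.506 mM, which leaves 0.244 mM unaccounted. Standing free, that remainder means a dose gain of 3.52 between 25.0 s and 120 s, whereas the readings show −0.0426.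

The weak link is the one-way assumption. With level rates in a step that sets a group free, single product times released group over substrate and remainder ought to coincide between flasks, and with the released group counted as the spent reagent the readings give 4.89 for the winter flask and, with a remainder of 0.404 mM, 4.90 for the noon flask. These readings therefore do not tell level rates from reagent lost by some unseen route, so this reckoning leaves the cause open between the two and holds the plateau: 76.0 % of the substrate gone, with the tris adduct and single product as averaged, at the asked time and long after.

The forecast says forward and back rates have come level, “a reversible equilibrium, reached quickly”, with 76 % gone, 5.3 % tris adduct, 56.5 % single product and 5.5 % tris adduct much later, so it names one of the two causes that this reckoning leaves open and stands slightly lower on the tris adduct.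

The flask gives: the reagent has run out first, with 75.6 % gone, 4.00 % tris adduct, 56.8 % single product and 4.00 % tris adduct much later.

    tris adduct ⇌ isomer of the product (K = 0.700, k = 0.0200 s⁻¹)
    reagent + single product → bis adduct + released group (k = 160 M⁻¹ s⁻¹)
    substrate + reagent → single product + released group (k = 470 M⁻¹ s⁻¹)
    reagent + tris adduct → tetra adduct + released group (k = 120 M⁻¹ s⁻¹)
    2 reagent → self-condensation product (k = 130 M⁻¹ s⁻¹)
    reagent + bis adduct → tris adduct + released group (k = 490 M⁻¹ s⁻¹)

Half of the conversion stood by 1.87 s and half of the self-condensation turnover by 1.28 s, and at 0.400 min this flask kept 1.34 % of its reagent, the limiting reagent, with the dose at 1.38. With reagent at 0 % by 2.00 min, tris adduct had passed into its isomer by a net 2.80 % at the asked time, when the dose read 1.41, while the neighbour flask charged with 3.0 mM of reagent ended at a dose of 3.69.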